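Over 30 min at 25 °C, 5 °C or −15 °C, or warm and then cold after 20 min, substrate reacts in a solution that takes up coupling partner from a held gas, and we ask how much of what reacted ends as target.

| setting | oak | cedar | maple | elm |
|---|---|---|---|---|
| substrate | 20 mM | 20 mM | 20 mM | 20 mM |
| gas | 0.69 mM (held) | 0.69 mM (held) | 0.69 mM (held) | 0.69 mM (held) |
| time | 30 min | 30 min | 30 min | 30 min |
| remark | at 25 °C until 20 min, from then on at −15 °C |  |  |  |
| temperature |  | 25 °C | 5 °C | −15 °C |

    target → over-reaction product (k1 = 1.37 × 10⁻⁴ s⁻¹, Ea1 = 83.0 kJ mol⁻¹)
    substrate + coupling partner → target (k2 = 0.923 L mol⁻¹ s⁻¹, Ea2 = 53.0 kJ mol⁻¹)
    2 substrate → side product B (k3 = 0.00928 L mol⁻¹ s⁻¹, Ea3 = 68.0 kJ mol⁻¹)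
    crystals ⇌ target, rate k4*(cs4 - [target]) while solid is left; crystals form when [target] > cs4 (cs4 = 0.91 mM, k4 = 0.0427 s⁻¹)
    gas ⇌ coupling partner, rate k5*(csat - [coupling partner]) (k5 = 0.0286 s⁻¹, csat = 0.69 mM)
    substrate → side product A (k6 = 6.23 × 10⁻⁵ s⁻¹, Ea6 = 99.0 kJ mol⁻¹)
    (constants at 5 °C)

- percentages count the substrate that a species holds: one side product B counts as two
- target is meant together with its crystals
- two of one species on the left: rate k times its square, two consumed each time
- solid, in amounts per volume of the solution: crystals
- at the start none of coupling partner is dissolved
- all constants are for 5 °C and move with temperature by the activation energies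

- the flask with the highest share of target in all that became target or side product A or side product B or over-reaction product ("all alike" if they lie within 1.5 percentage points) (oak / cedar / maple / elm / all alike)
- share of target in all that became target or side product A or side product B or over-reaction product, oak
- share of target in all that became target or side product A or side product B or over-reaction product, cedar
- share of target in all that became target or side product A or side product B or over-reaction product, maple
- share of target in all that became target or side product A or side product B or over-reaction product, elm

We carry one quantity, the coupling share: the coupling flow divided by the sum of the three flows that consume substrate, with the flask at its full charge. For elm, let the appetite be the coupling constant times [substrate], here 0.188 min⁻¹, while the transfer coefficient is 1.7 min⁻¹.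

Two extreme flasks can be solved in the head. If transfer were instantaneous, [coupling partner] would stand at saturation and elm's coupling flow would be 0.129 mM min⁻¹. If every arriving partner reacted at once, the flow would be the transfer ceiling, 1.18 mM min⁻¹. The real flow lies below both, since the two resistances add in series. It sits near the smaller one, because in elm transfer is faster than the appetite, which makes coupling the rate-limiting step of the pair. Partner starts at zero and approaches its steady level with a time constant of about 0.530 min, short beside the 30 min of the run:

[coupling partner] = saturation / (1 + appetite / transfer coefficient) = 0.622 mM

coupling flow = appetite × [coupling partner] = 0.117 mM min⁻¹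

side product B route = 0.0457 mM min⁻¹

side product A route = 0.00271 mM min⁻¹

coupling share, elm = 70.7%

In cedar the appetite is 5.15 min⁻¹, which exceeds the transfer coefficient, so there the ceiling binds, and the same reckoning gives 16.4%. Maple gives 47.2%. As substrate falls, the side product B route falls with its square, so the running share climbs from these starting values. We therefore expect elm first, a little above its figure, and oak close to cedar, whose course it follows until the switch.

The forecast gave 27% for oak, 23.5% for cedar, 58.5% for maple and 72.5% for elm, holding that “the cold flask is the most selective”. Its first place is ours, and its figures for cedar, maple and elm stand above our starting shares.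

The simulation gives 26.4% for oak, 22.8% for cedar, 58.6% for maple and 72.3% for elm, which leaves elm first, with elm's share over the whole run 1.6 percentage points above its starting coupling share of 70.7%. On the neighbour of elm charged with 34 mM of substrate, the appetite becomes 0.319 min⁻¹, the coupling flow 0.186 mM min⁻¹ and the side product B route 0.132 mM min⁻¹, so the starting coupling share drops to 57.6%. Over its whole run that neighbour reads 60.4%, less than elm's 72.3%.

The numbers come from no measurement.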